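## Structural features

The target is a germacranolide: a ten-membered carbocycle (C1–C10) trans-fused at C6–C7 to an α-methylene-γ-butyrolactone (ring oxygen on C6, carbonyl C12, exocyclic C11=C13). C6, C7 and C8 are contiguous stereocentres, all R: H6 and H7 are trans on the lactone, and O8 is syn to C6 when C9–C8–C7–C11 is drawn as a zigzag; O8 carries the 3-methylbutanoate. The ring holds two trisubstituted alkenes, C4=C5 (hydroxymethyl C15 on C4) and C1=C10 (formyl C14 on C10); both are E by the sequence rules but cis within the ring, because C15 and C14 outrank the ring carbons C3 and C9. The fragile groups are the two Michael acceptors (methylene lactone, enal), the allylic C6–O bond, the 1,3-related O6/O8 acyl groups (acyl shift, isomerisation to the 8,12-lactone) and the free allylic alcohol. The real difficulties are closing a ten-membered ring, keeping C14 (aldehyde) apart from C15 (alcohol), and setting C6–C7–C8 so that the lactone closes on O6 and not on O8. The key step uses the acyl carbon on C10: a phosphonate on C10 next to a C14 thioester gives a soft carbanion that olefinates a C1 aldehyde, and the geometry this reaction prefers (C2 trans to C14) is the ring-cis geometry of C1=C10.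

## Logic of the disconnections

33 from 32. The O–Si bond at C15 is cut. The allylic alcohol is freed last because a free O15 would interfere with every acylation and oxidation-level change before it. The demand is a fluoride cleavage that leaves two Michael acceptors and the O8 ester alone. The silyl group must also have survived aqueous acid at 26 → 27, so it is tert-butyldiphenylsilyl and not tert-butyldimethylsilyl.

32 from 30 (through 31). C11=C13 is traced back to a C13–N bond and C11–H. The methylene lactone lies six atoms from C10 and would trap the C10 carbanion in a six-membered Michael ring; it would also be reduced at 29 → 30. The gain is that the most electrophilic group is absent in all late steps. The demand is that N-methylation and bicarbonate elimination are the only reactions of 30 under those conditions.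

30 from 29. C14–H is traced back to C14–S. A thioester is the one carboxyl derivative that a silane/palladium pair takes to the aldehyde while lactone and ester stay, so C14 and C15 differ in oxidation level from the outset. The demand is a reduction that stops at the aldehyde and spares C1=C10.

29 from 28 (key step). C1=C10 is cut. It is the retron of a phosphonate olefination, the only ring bond that forms without a stereocentre, and its geometry corrects itself. The gain is the loss of the medium ring: 28 is a chain on a lactone. The demand is that ring closure beats dimerisation and that the base neither releases the amine nor attacks the esters.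

28 from 27, and 27 from 26. The C14–S bond is cut, then the C14 tert-butyl ester and the C1 acetal are restored. A C14 thioester next to a free O8 would close to a γ-lactone, so C14 travels as a tert-butyl ester until O8 is acylated; the acetal hides C1 from the amine and from carbanions. The demand is one acid treatment that frees C14 and C1 but keeps the O15 silyl ether, and a thioesterification in which the thiol finds no Michael acceptor.

26 from 25. The C13–N bond is cut. The mask goes on as soon as the methylene lactone exists and before any thiol or carbanion is present. The demand is conjugate addition faster than ester aminolysis.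

25 from 23 (through 24), and 23 from 21 and 22. The lactone C12–O6 bond and the O8–acyl bond are cut. Acylating O8 first leaves O6 as the only hydroxyl that can close on C12, which fixes the regiochemistry of lactonisation. The demand is a desilylation and lactonisation under mild acid, since base could shift the acyl group from O8 to O6.

21 from 14 and 19. The C7–C8 bond is cut, which splits the chain into two fragments of similar size. The forward allylation makes C7, C8 and the C11=C13 unit at once. The demands are 7,8-syn addition, attack on the C7 face anti to the C6–O bond, and no lactonisation of the new O8 alkoxide.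

19 from 17 (through 18), and 17 from 15 and 16. C8=O is traced to a terminal alkene and the C9–C10 bond is cut. Bringing phosphorus in with a phosphonoacetate avoids a late Arbuzov reaction at a secondary carbon beside an amine and a thioester. The demand is mono-alkylation and an ozonolysis that stops at the aldehyde.

14 from 13, and 13 from 10 and 11 (through 12). The C13–Br bond is cut with allylic transposition, then the C7–C11 bond. The gain is that the whole allyl donor comes from an aldehyde and a three-carbon acrylate unit. The demand is a Z-configured bromide (C6 cis to C13) and an addition to 10 that does not epimerise C6.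

10 from 9, 9 from 8, 8 from 7. These change functional groups at C6 and C7 only: the aldehyde goes back to a silyl ether, the two silyl ethers to a diol, the diol to its acetonide. The demand is selectivity between primary and secondary silyl ethers and between a ketal and the C1 acetal.

7 from 6, 6 from 5, and 5 from 3 and 4. The O15–Si bond, the C15 oxidation level and then C4=C5 are cut. The olefination joins the chiral-pool carbon C6 to the C1–C4 chain and sets the alkene. The demand is E selectivity (C6 trans to C15) and no epimerisation of 4.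

3 from 1 and 2. The C3–C4 bond is cut. Both pieces are commercial and C1 arrives protected. The demand is mono-alkylation.

## Other disconnections considered

Alternative 1: The cut is C5–C6 together with the lactone C12–O bond. Forward, the open-chain alkenyl iodide aldehyde A1 would be treated with CrCl2 and catalytic NiCl2; the alkenylchromium adds to the C6 aldehyde and the C6 alkoxide closes on the methyl ester to give A2.
- In favour: carbocycle and lactone form in one operation, the reaction is a standard medium-ring closure, and no carbanion is involved.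
- Against: C6 is created during ring closure and must be controlled by C7 and by the ring. In A1 the C7 centre is α to the aldehyde and allylic, so it can epimerise or move into conjugation before coupling. A2 still needs O8 desilylation, acylation, PMB removal, C14 oxidation and O15 desilylation.
- Comparison: the chosen plan sets no stereocentre in its ring closure and needs three steps after it, against about five here. Alternative 1 is the better plan on one point: the methylene lactone needs no mask, and two rings are made at once.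

Alternative 2: The cut is C7–C8 inside the ring. Forward, CrCl2 converts the allylic bromide of the open-chain aldehyde A3 into an allylchromium that adds through C7 to the C8 aldehyde, giving the ten-membered hydroxy ester A4.
- In favour: this is the same bond and the same chair transition state as the fragment union of the chosen plan, the conditions are neutral, and this kind of closure is the best documented for ten-membered germacrane rings.
- Against: C7 and C8 are both set while the ring closes, so the chair must fit inside a strained ten-membered transition state and the syn preference is less certain than in the open chain. A4 needs acylation, acid lactonisation of a tert-butyl ester, PMB removal, oxidation and desilylation.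
- Comparison: on mechanism the two plans use the same chemistry in opposite order. Alternative 2 is the equal of the chosen plan in convergence and the better one in precedent for the ring closure and in needing no mask at C13. The chosen plan is better in stereochemical predictability and in step count after ring closure.

Alternative 3: The cut is C1–C2. Forward, NiI2 with 2,2′-bipyridine and Mn couples the C1 alkenyl bromide with the C2 alkyl iodide of A5 to give A6.
- In favour: no stereocentre is formed, lactone and O8 ester are already in place, and only PMB removal, oxidation and desilylation remain.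
- Against: cross-electrophile coupling to a ten-membered ring has little precedent. The free methylene lactone is exposed to low-valent nickel and to the C2 alkyl radical (conjugate reduction or radical addition). The alkenyl bromide geometry must be made pure and kept, and reduction or dimerisation of the iodide competes.
- Comparison: Alternative 3 equals the chosen plan in steps after ring closure. It is weaker on mechanism, because a radical/organonickel closure cannot correct alkene geometry, whereas the reversible addition of the chosen plan can.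

Key step: step 18

Assumptions and checks:
- Germacrane numbering is used throughout.
- C10 (phosphonate carbon) and the carbinol C7 of 13 are carried as epimer mixtures because both become sp2; C11 of 26–31 is drawn as the expected 11R epimer and is erased in step 20.
- The configurations of 28 and 29 were checked against the target (C6, C7, C8 unchanged; aldehyde carbon of 4 becomes C5), and no stereochemical correction was needed.
- Design changes: O15 is protected as the tert-butyldiphenylsilyl ether, the phosphonate enters with fragment 19, and the thioester is made only after O8 is acylated.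

Step 1
Reactants: 1 triethyl phosphonoacetate; 2 2-(2-bromoethyl)-1,3-dioxolane
Product: 3 ethyl 2-(diethoxyphosphoryl)-4-(1,3-dioxolan-2-yl)butanoate (racemic)
Conditions: NaH, DMF, 0 → 60 °C
Reagents that add atoms: none
Why: SN2 C-alkylation of the sodium phosphonoacetate carbanion by a primary bromide joins C3 to C4 and brings C1 in as an acetal; a slight excess of 1 limits dialkylation.

Step 2
Reactants: 3 alkylated phosphonate; 4 (S)-2,2-dimethyl-1,3-dioxolane-4-carbaldehyde
Product: 5 ethyl (E)-2-[2-(1,3-dioxolan-2-yl)ethyl]-3-[(4R)-2,2-dimethyl-1,3-dioxolan-4-yl]prop-2-enoate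
Conditions: LiCl, DBU, MeCN, 0 °C → rt
Reagents that add atoms: none
Why: Horner–Wadsworth–Emmons olefination under LiCl/amine conditions; the equilibrating stabilised carbanion should place C6 trans to the ester carbon C15, which is the C4=C5 geometry of the target, and the weak base should spare the α-centre of 4, which becomes C6.

Step 3
Reactants: 5 enoate
Product: 6 (E)-2-[2-(1,3-dioxolan-2-yl)ethyl]-3-[(4R)-2,2-dimethyl-1,3-dioxolan-4-yl]prop-2-en-1-ol
Conditions: iBu2AlH, CH2Cl2, −78 → 0 °C; aq. KNaC4H4O6
Reagents that add atoms: none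
Why: 1,2-reduction of the conjugated ester by the aluminium hydride gives the C15 allylic alcohol; both acetals are inert to hydride.

Step 4
Reactants: 6 allylic alcohol
Product: 7 tert-butyl{[(2E)-2-[2-(1,3-dioxolan-2-yl)ethyl]-3-[(4R)-2,2-dimethyl-1,3-dioxolan-4-yl]prop-2-enyl]oxy}diphenylsilane
Conditions: tBuPh2SiCl, imidazole, DMF, rt
Reagents that add atoms: tert-butyl(chloro)diphenylsilane, CC(C)(C)[Si](Cl)(c1ccccc1)c1ccccc1
Why: Silylation of the primary alcohol; this silyl ether should survive the aqueous acid of steps 5 and 16, which a tert-butyldimethylsilyl ether would not.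

Step 5
Reactants: 7 silyl ether
Product: 8 (2R,3E)-4-{[tert-butyl(diphenyl)silyl]oxymethyl}-6-(1,3-dioxolan-2-yl)hex-3-ene-1,2-diol
Conditions: AcOH/H2O/THF (4:1:1), rt → 40 °C
Reagents that add atoms: none
Why: Acid hydrolysis of the isopropylidene ketal, which ionises far more readily than the aldehyde-derived dioxolane at C1; the silyl ether is stable to aqueous acetic acid.

Step 6
Reactants: 8 diol
Product: 9 tert-butyl{[(2E,4R)-2-[2-(1,3-dioxolan-2-yl)ethyl]-4,5-bis(triethylsilyloxy)pent-2-enyl]oxy}diphenylsilane
Conditions: Et3SiCl, imidazole, DMAP (cat.), CH2Cl2, 0 °C → rt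
Reagents that add atoms: chlorotriethylsilane, CC[Si](Cl)(CC)CC
Why: Exhaustive silylation of both hydroxyls; the two triethylsilyl ethers are told apart in the next step by their primary/secondary nature.

Step 7
Reactants: 9 bis(triethylsilyl) ether
Product: 10 (2R,3E)-4-{[tert-butyl(diphenyl)silyl]oxymethyl}-6-(1,3-dioxolan-2-yl)-2-(triethylsilyloxy)hex-3-enal
Conditions: (COCl)2, DMSO, CH2Cl2, −78 → −30 °C; then Et3N, −78 → 0 °C
Reagents that add atoms: none
Why: Swern oxidation applied directly to the silyl ether: the chlorosulfonium reagent cleaves and oxidises the primary triethylsilyl ether to the C7 aldehyde and leaves the secondary one; low temperature and short base contact should keep the doubly activated C6–H from epimerising.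

Step 8
Reactants: 10 aldehyde; 11 methyl propiolate
Product: 13 methyl (4R,5E)-6-{[tert-butyl(diphenyl)silyl]oxymethyl}-8-(1,3-dioxolan-2-yl)-3-hydroxy-2-methylidene-4-(triethylsilyloxy)oct-5-enoate (both C3 epimers), via vinylalane 12 (not isolated)
Conditions: 11, iBu2AlH, N-methylmorpholine N-oxide, THF, 0 °C; then 10, 0 °C → rt
Reagents that add atoms: none
Why: Hydroalumination of the propiolate gives an α-aluminated acrylate that adds to the aldehyde (vinylalumination), giving the Morita–Baylis–Hillman adduct without days of amine base that would endanger C6; the new carbinol centre C7 is uncontrolled and is erased in step 9.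

Step 9
Reactants: 13 hydroxy acrylate
Product: 14 methyl (2Z,4R,5E)-2-(bromomethyl)-6-{[tert-butyl(diphenyl)silyl]oxymethyl}-8-(1,3-dioxolan-2-yl)-4-(triethylsilyloxy)octa-2,5-dienoate
Conditions: NBS, Me2S, CH2Cl2, 0 °C → rt
Reagents that add atoms: N-bromosuccinimide, O=C1CCC(=O)N1Br
Why: The alcohol is activated as an alkoxysulfonium salt and bromide attacks C13 in an SN2′ sense (allylic transposition of a Morita–Baylis–Hillman alcohol); the conjugated alkene forms with C6 trans to the ester and cis to CH2Br (Z), the geometry the allylation needs.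

Step 10
Reactants: 15 tert-butyl 2-(diethoxyphosphoryl)acetate; 16 3-bromoprop-1-ene
Product: 17 tert-butyl 2-(diethoxyphosphoryl)pent-4-enoate (racemic)
Conditions: NaH, THF, 0 °C → rt
Reagents that add atoms: none
Why: SN2 alkylation of the phosphonoacetate carbanion; the C10 phosphonate of the key step is in place from the outset and the allyl group is the latent C8 aldehyde.

Step 11
Reactants: 17 allyl phosphonoacetate
Product: 19 tert-butyl 2-(diethoxyphosphoryl)-4-oxobutanoate (racemic), via ozonide 18 (not isolated)
Conditions: O3, CH2Cl2, −78 °C; then PPh3, −78 °C → rt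
Reagents that add atoms: ozone, [O-][O+]=O
Why: Ozonolysis of the terminal alkene with reductive work-up gives the C8 aldehyde; ester and phosphonate are inert to ozone.

Step 12
Reactants: 14 allylic bromide; 19 aldehyde
Product: 21 7-tert-butyl 1-methyl (3R,4R)-6-(diethoxyphosphoryl)-4-hydroxy-2-methylidene-3-[(1R,2E)-3-{[tert-butyl(diphenyl)silyl]oxymethyl}-5-(1,3-dioxolan-2-yl)-1-(triethylsilyloxy)pent-2-enyl]heptanedioate (6R,7R,8R in germacrane numbering; both C10 epimers), via trimethylsilyl ether 20 (not isolated)
Conditions: CrCl2 (15 mol%), Mn, Me3SiCl, THF, rt; then citric acid, MeOH, 0 °C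
Reagents that add atoms: none
Why: Nozaki–Hiyama-type 2-(alkoxycarbonyl)allylation catalytic in chromium: the Z-configured allylchromium adds through C7 in a chair transition state with C6 axial, which should give the 7,8-syn adduct, and C6 should react in the rotamer with H6 eclipsing the alkene and the C6–O bond anti to the aldehyde (Felkin–Anh type), which gives the required 6,7 relation. The chromium alkoxide is silylated as it forms and the C14 ester is tert-butyl, so O8 cannot lactonise on C12 or C14.

Step 13
Reactants: 21 hydroxy diester; 22 3-methylbutanoic anhydride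
Product: 23 7-tert-butyl 1-methyl (3R,4R)-6-(diethoxyphosphoryl)-2-methylidene-4-(3-methylbutanoyloxy)-3-[(1R,2E)-3-{[tert-butyl(diphenyl)silyl]oxymethyl}-5-(1,3-dioxolan-2-yl)-1-(triethylsilyloxy)pent-2-enyl]heptanedioate
Conditions: DMAP, Et3N, CH2Cl2, 0 °C → rt
Reagents that add atoms: none
Why: DMAP-catalysed acylation of the secondary alcohol; it is done before O6 is freed so that only O6 can later close on C12, and before any thioester exists that O8 could attack.

Step 14
Reactants: 23 acylated diester
Product: 25 tert-butyl (4R)-4-[(2R,3R)-2-[(1E)-2-{[tert-butyl(diphenyl)silyl]oxymethyl}-4-(1,3-dioxolan-2-yl)but-1-enyl]-4-methylidene-5-oxooxolan-3-yl]-2-(diethoxyphosphoryl)-4-(3-methylbutanoyloxy)butanoate, via hydroxy ester 24 (not isolated)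
Conditions: HF·pyridine, pyridine, THF, 0 °C; then PPTS (cat.), PhMe, 50 °C
Reagents that add atoms: none
Why: Fluoride cleaves the secondary triethylsilyl ether much faster than the primary tert-butyldiphenylsilyl ether; the free O6 then closes on the C12 methyl ester under mild acid (5-exo-trig acyl substitution) to the trans-fused methylene lactone, without base that could shift the O8 acyl group.

Step 15
Reactants: 25 methylene lactone
Product: 26 tert-butyl (4R)-4-[(2R,3R,4R)-2-[(1E)-2-{[tert-butyl(diphenyl)silyl]oxymethyl}-4-(1,3-dioxolan-2-yl)but-1-enyl]-4-[(dimethylamino)methyl]-5-oxooxolan-3-yl]-2-(diethoxyphosphoryl)-4-(3-methylbutanoyloxy)butanoate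
Conditions: Me2NH (2 M in THF), THF, 0 °C → rt
Reagents that add atoms: dimethylamine, CNC
Why: Aza-Michael addition to the methylene lactone, far faster than aminolysis of the esters; protonation under equilibrating conditions should give the epimer with C13 trans to C8 (11R), and this centre is erased in step 20.

Step 16
Reactants: 26 amine adduct
Product: 27 (4R)-4-[(2R,3R,4R)-2-[(1E)-2-{[tert-butyl(diphenyl)silyl]oxymethyl}-5-oxopent-1-enyl]-4-[(dimethylamino)methyl]-5-oxooxolan-3-yl]-2-(diethoxyphosphoryl)-4-(3-methylbutanoyloxy)butanoic acid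
Conditions: CF3CO2H/CH2Cl2/H2O (10:10:1), 0 °C → rt
Reagents that add atoms: water, O
Why: Acidolysis of the tert-butyl ester and hydrolysis of the dioxolane in one operation; the protonated amine cannot eliminate, and the lactone, the O8 ester and the tert-butyldiphenylsilyl ether should tolerate aqueous trifluoroacetic acid for the time needed.

Step 17
Reactants: 27 aldehyde acid
Product: 28 S-ethyl (4R)-4-[(2R,3R,4R)-2-[(1E)-2-{[tert-butyl(diphenyl)silyl]oxymethyl}-5-oxopent-1-enyl]-4-[(dimethylamino)methyl]-5-oxooxolan-3-yl]-2-(diethoxyphosphoryl)-4-(3-methylbutanoyloxy)butanethioate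
Conditions: EtSH, EDC·HCl, DMAP (cat.), CH2Cl2, 0 °C → rt
Reagents that add atoms: ethanethiol, CCS
Why: Carbodiimide (Steglich-type) thioesterification of the α-phosphono acid; the thiol adds only reversibly to the C1 aldehyde, and C13 is already masked, so no thia-Michael addition can occur.

Step 18
Reactants: 28 phosphonate aldehyde
Product: 29 S-ethyl (1(10)E,4E,6R,7R,8R,11R)-15-[tert-butyl(diphenyl)silyl]oxy-13-(dimethylamino)-8-(3-methylbutanoyloxy)-11,13-dihydrogermacra-1(10),4-dien-12,6-olide-14-thioate
Conditions: LiCl, DBU, MeCN (1 mM, slow addition of 28), rt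
Reagents that add atoms: none
Why: DBU deprotonates the lithium-chelated phosphonate–thioester at C10; the carbanion adds reversibly to the C1 aldehyde, the lithium alkoxide closes to an oxaphosphetane, and this collapses to C1=C10 and lithium diethyl phosphate. The closest known reaction type is the intramolecular Horner–Wadsworth–Emmons macrocyclisation with LiCl and an amine base, common for macrolides and rarer for ten-membered carbocycles. The ten-membered ring closes by attack of C10 on the exocyclic C1 carbonyl (10-exo-trig) followed by syn-elimination; the chain ends sit on the neighbouring lactone carbons C6 and C7, and the ring-cis C4=C5 alkene turns the C1 arm back towards C10. No stereocentre is formed, and both C10 epimers of 28 converge on 29. The selectivity needed is alkene geometry: reversible addition lets the system reach the alkene with C14 trans to C2 (E), which is also the ring-cis and less strained arrangement, so thermodynamics and ring size point the same way. Chemoselectivity rests on the soft carbanion, which should ignore the lactone and ester carbonyls, and on the amine mask at C13, which removes the six-membered Michael closure. High dilution suppresses dimerisation, and the mild base should spare the β-amino lactone and the O8 ester.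

Step 19
Reactants: 29 macrocyclic thioester
Product: 30 (1(10)E,4E,6R,7R,8R,11R)-15-[tert-butyl(diphenyl)silyl]oxy-13-(dimethylamino)-8-(3-methylbutanoyloxy)-14-oxo-11,13-dihydrogermacra-1(10),4-dien-12,6-olide
Conditions: Et3SiH, Pd/C, acetone, rt
Reagents that add atoms: none
Why: Fukuyama reduction: the C–S bond adds oxidatively to zerovalent palladium, hydride is transferred from silicon and reductive elimination gives the aldehyde and stops there; lactone and ester are inert, and C13 is still masked, so the methylene lactone cannot be reduced.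

Step 20
Reactants: 30 amino enal
Product: 32 (1(10)E,4E,6R,7R,8R)-15-[tert-butyl(diphenyl)silyl]oxy-8-(3-methylbutanoyloxy)-14-oxogermacra-1(10),4,11(13)-trien-12,6-olide, via trimethylammonium iodide 31 (not isolated)
Conditions: MeI, THF, rt; then aq. NaHCO3, rt
Reagents that add atoms: none
Why: N-Methylation turns the amine into a leaving group and bicarbonate induces E1cB (Hofmann-type) elimination across C11–C13, restoring the exocyclic methylene; the base is too weak to touch the enal or the O8 ester.

Step 21
Reactants: 32 silyl-protected target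
Product: 33 (1(10)E,4E,6R,7R,8R)-15-hydroxy-8-(3-methylbutanoyloxy)-14-oxogermacra-1(10),4,11(13)-trien-12,6-olide (CNP0345200.3)
Conditions: HF·pyridine, pyridine, THF, 0 °C → rt
Reagents that add atoms: none
Why: Fluoride cleaves the Si–O bond under buffered, non-basic conditions that should leave both Michael acceptors and the ester alone.

## Compound list

1 | triethyl phosphonoacetate | CCOC(=O)CP(=O)(OCC)OCC | starting material
2 | 2-(2-bromoethyl)-1,3-dioxolane | BrCCC1OCCO1 | starting material
3 | ethyl 2-(diethoxyphosphoryl)-4-(1,3-dioxolan-2-yl)butanoate (racemic) | CCOC(=O)C(CCC1OCCO1)P(=O)(OCC)OCC | intermediate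
4 | (S)-2,2-dimethyl-1,3-dioxolane-4-carbaldehyde | O=C[C@@H]1COC(C)(C)O1 | starting material
5 | ethyl (E)-2-[2-(1,3-dioxolan-2-yl)ethyl]-3-[(4R)-2,2-dimethyl-1,3-dioxolan-4-yl]prop-2-enoate | CCOC(=O)/C(CCC1OCCO1)=C/[C@@H]1COC(C)(C)O1 | intermediate
6 | (E)-2-[2-(1,3-dioxolan-2-yl)ethyl]-3-[(4R)-2,2-dimethyl-1,3-dioxolan-4-yl]prop-2-en-1-ol | OC/C(CCC1OCCO1)=C/[C@@H]1COC(C)(C)O1 | intermediate
7 | tert-butyl{[(2E)-2-[2-(1,3-dioxolan-2-yl)ethyl]-3-[(4R)-2,2-dimethyl-1,3-dioxolan-4-yl]prop-2-enyl]oxy}diphenylsilane | CC(C)(C)[Si](c1ccccc1)(c1ccccc1)OC/C(CCC1OCCO1)=C/[C@@H]1COC(C)(C)O1 | intermediate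
8 | (2R,3E)-4-{[tert-butyl(diphenyl)silyl]oxymethyl}-6-(1,3-dioxolan-2-yl)hex-3-ene-1,2-diol | OC[C@H](O)/C=C(/CO[Si](c1ccccc1)(c1ccccc1)C(C)(C)C)CCC1OCCO1 | intermediate
9 | tert-butyl{[(2E,4R)-2-[2-(1,3-dioxolan-2-yl)ethyl]-4,5-bis(triethylsilyloxy)pent-2-enyl]oxy}diphenylsilane | CC[Si](CC)(CC)OC[C@H](O[Si](CC)(CC)CC)/C=C(/CO[Si](c1ccccc1)(c1ccccc1)C(C)(C)C)CCC1OCCO1 | intermediate
10 | (2R,3E)-4-{[tert-butyl(diphenyl)silyl]oxymethyl}-6-(1,3-dioxolan-2-yl)-2-(triethylsilyloxy)hex-3-enal | O=C[C@H](O[Si](CC)(CC)CC)/C=C(/CO[Si](c1ccccc1)(c1ccccc1)C(C)(C)C)CCC1OCCO1 | intermediate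
11 | methyl propiolate | C#CC(=O)OC | starting material
12 | [1-(methoxycarbonyl)ethenyl]bis(2-methylpropyl)alane (vinylalane, not isolated) | C=C(C(=O)OC)[Al](CC(C)C)CC(C)C | intermediate
13 | methyl (4R,5E)-6-{[tert-butyl(diphenyl)silyl]oxymethyl}-8-(1,3-dioxolan-2-yl)-3-hydroxy-2-methylidene-4-(triethylsilyloxy)oct-5-enoate (both C3 epimers) | C=C(C(=O)OC)C(O)[C@H](O[Si](CC)(CC)CC)/C=C(/CO[Si](c1ccccc1)(c1ccccc1)C(C)(C)C)CCC1OCCO1 | intermediate
14 | methyl (2Z,4R,5E)-2-(bromomethyl)-6-{[tert-butyl(diphenyl)silyl]oxymethyl}-8-(1,3-dioxolan-2-yl)-4-(triethylsilyloxy)octa-2,5-dienoate | BrC/C(C(=O)OC)=C\[C@H](O[Si](CC)(CC)CC)/C=C(/CO[Si](c1ccccc1)(c1ccccc1)C(C)(C)C)CCC1OCCO1 | intermediate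
15 | tert-butyl 2-(diethoxyphosphoryl)acetate | CCOP(=O)(CC(=O)OC(C)(C)C)OCC | starting material
16 | 3-bromoprop-1-ene | C=CCBr | starting material
17 | tert-butyl 2-(diethoxyphosphoryl)pent-4-enoate (racemic) | C=CCC(C(=O)OC(C)(C)C)P(=O)(OCC)OCC | intermediate
18 | tert-butyl 2-(diethoxyphosphoryl)-3-(1,2,4-trioxolan-3-yl)propanoate (ozonide, not isolated) | CCOP(=O)(OCC)C(CC1OCOO1)C(=O)OC(C)(C)C | intermediate
19 | tert-butyl 2-(diethoxyphosphoryl)-4-oxobutanoate (racemic) | O=CCC(C(=O)OC(C)(C)C)P(=O)(OCC)OCC | intermediate
20 | 4-O-trimethylsilyl ether of 21 (3R,4R,1′R; not isolated) | C=C(C(=O)OC)[C@@H]([C@H](O[Si](CC)(CC)CC)/C=C(/CO[Si](c1ccccc1)(c1ccccc1)C(C)(C)C)CCC1OCCO1)[C@H](O[Si](C)(C)C)CC(C(=O)OC(C)(C)C)P(=O)(OCC)OCC | intermediate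
21 | 7-tert-butyl 1-methyl (3R,4R)-6-(diethoxyphosphoryl)-4-hydroxy-2-methylidene-3-[(1R,2E)-3-{[tert-butyl(diphenyl)silyl]oxymethyl}-5-(1,3-dioxolan-2-yl)-1-(triethylsilyloxy)pent-2-enyl]heptanedioate (C10 epimers) | C=C(C(=O)OC)[C@@H]([C@H](O[Si](CC)(CC)CC)/C=C(/CO[Si](c1ccccc1)(c1ccccc1)C(C)(C)C)CCC1OCCO1)[C@H](O)CC(C(=O)OC(C)(C)C)P(=O)(OCC)OCC | intermediate
22 | 3-methylbutanoic anhydride | CC(C)CC(=O)OC(=O)CC(C)C | starting material
23 | 7-tert-butyl 1-methyl (3R,4R)-6-(diethoxyphosphoryl)-2-methylidene-4-(3-methylbutanoyloxy)-3-[(1R,2E)-3-{[tert-butyl(diphenyl)silyl]oxymethyl}-5-(1,3-dioxolan-2-yl)-1-(triethylsilyloxy)pent-2-enyl]heptanedioate | C=C(C(=O)OC)[C@@H]([C@H](O[Si](CC)(CC)CC)/C=C(/CO[Si](c1ccccc1)(c1ccccc1)C(C)(C)C)CCC1OCCO1)[C@H](OC(=O)CC(C)C)CC(C(=O)OC(C)(C)C)P(=O)(OCC)OCC | intermediate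
24 | 23 without the triethylsilyl group: free C6–OH, same spatial arrangement (formally 3S,4R,1′R; not isolated) | C=C(C(=O)OC)[C@@H]([C@H](O)/C=C(/CO[Si](c1ccccc1)(c1ccccc1)C(C)(C)C)CCC1OCCO1)[C@H](OC(=O)CC(C)C)CC(C(=O)OC(C)(C)C)P(=O)(OCC)OCC | intermediate
25 | tert-butyl (4R)-4-[(2R,3R)-2-[(1E)-2-{[tert-butyl(diphenyl)silyl]oxymethyl}-4-(1,3-dioxolan-2-yl)but-1-enyl]-4-methylidene-5-oxooxolan-3-yl]-2-(diethoxyphosphoryl)-4-(3-methylbutanoyloxy)butanoate | C=C1C(=O)O[C@H](/C=C(/CO[Si](c2ccccc2)(c2ccccc2)C(C)(C)C)CCC2OCCO2)[C@H]1[C@H](OC(=O)CC(C)C)CC(C(=O)OC(C)(C)C)P(=O)(OCC)OCC | intermediate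
26 | tert-butyl (4R)-4-[(2R,3R,4R)-2-[(1E)-2-{[tert-butyl(diphenyl)silyl]oxymethyl}-4-(1,3-dioxolan-2-yl)but-1-enyl]-4-[(dimethylamino)methyl]-5-oxooxolan-3-yl]-2-(diethoxyphosphoryl)-4-(3-methylbutanoyloxy)butanoate | CN(C)C[C@@H]1C(=O)O[C@H](/C=C(/CO[Si](c2ccccc2)(c2ccccc2)C(C)(C)C)CCC2OCCO2)[C@H]1[C@H](OC(=O)CC(C)C)CC(C(=O)OC(C)(C)C)P(=O)(OCC)OCC | intermediate
27 | (4R)-4-[(2R,3R,4R)-2-[(1E)-2-{[tert-butyl(diphenyl)silyl]oxymethyl}-5-oxopent-1-enyl]-4-[(dimethylamino)methyl]-5-oxooxolan-3-yl]-2-(diethoxyphosphoryl)-4-(3-methylbutanoyloxy)butanoic acid | CN(C)C[C@@H]1C(=O)O[C@H](/C=C(/CO[Si](c2ccccc2)(c2ccccc2)C(C)(C)C)CCC=O)[C@H]1[C@H](OC(=O)CC(C)C)CC(C(=O)O)P(=O)(OCC)OCC | intermediate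
28 | S-ethyl (4R)-4-[(2R,3R,4R)-2-[(1E)-2-{[tert-butyl(diphenyl)silyl]oxymethyl}-5-oxopent-1-enyl]-4-[(dimethylamino)methyl]-5-oxooxolan-3-yl]-2-(diethoxyphosphoryl)-4-(3-methylbutanoyloxy)butanethioate (precursor of the key step) | CN(C)C[C@@H]1C(=O)O[C@H](/C=C(/CO[Si](c2ccccc2)(c2ccccc2)C(C)(C)C)CCC=O)[C@H]1[C@H](OC(=O)CC(C)C)CC(C(=O)SCC)P(=O)(OCC)OCC | intermediate
29 | S-ethyl (1(10)E,4E,6R,7R,8R,11R)-15-[tert-butyl(diphenyl)silyl]oxy-13-(dimethylamino)-8-(3-methylbutanoyloxy)-11,13-dihydrogermacra-1(10),4-dien-12,6-olide-14-thioate (product of the key step) | CN(C)C[C@@H]1C(=O)O[C@@H]2/C=C(/CO[Si](c3ccccc3)(c3ccccc3)C(C)(C)C)CC/C=C(/C(=O)SCC)C[C@@H](OC(=O)CC(C)C)[C@@H]12 | intermediate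
30 | (1(10)E,4E,6R,7R,8R,11R)-15-[tert-butyl(diphenyl)silyl]oxy-13-(dimethylamino)-8-(3-methylbutanoyloxy)-14-oxo-11,13-dihydrogermacra-1(10),4-dien-12,6-olide | CN(C)C[C@@H]1C(=O)O[C@@H]2/C=C(/CO[Si](c3ccccc3)(c3ccccc3)C(C)(C)C)CC/C=C(/C=O)C[C@@H](OC(=O)CC(C)C)[C@@H]12 | intermediate
31 | N,N,N-trimethylammonium iodide of 30 (13-trimethylammonio; not isolated) | C[N+](C)(C)C[C@@H]1C(=O)O[C@@H]2/C=C(/CO[Si](c3ccccc3)(c3ccccc3)C(C)(C)C)CC/C=C(/C=O)C[C@@H](OC(=O)CC(C)C)[C@@H]12.[I-] | intermediate
32 | (1(10)E,4E,6R,7R,8R)-15-[tert-butyl(diphenyl)silyl]oxy-8-(3-methylbutanoyloxy)-14-oxogermacra-1(10),4,11(13)-trien-12,6-olide | C=C1C(=O)O[C@@H]2/C=C(/CO[Si](c3ccccc3)(c3ccccc3)C(C)(C)C)CC/C=C(/C=O)C[C@@H](OC(=O)CC(C)C)[C@@H]12 | intermediate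
33 | (1(10)E,4E,6R,7R,8R)-15-hydroxy-8-(3-methylbutanoyloxy)-14-oxogermacra-1(10),4,11(13)-trien-12,6-olide | C=C1C(=O)O[C@@H]2/C=C(/CO)CC/C=C(/C=O)C[C@@H](OC(=O)CC(C)C)[C@@H]12 | target

## Step count and least certain steps

Total: 21 steps. Longest linear sequence: 19 steps (steps 1–9 and 12–21); the second branch (steps 10–11) joins at step 12.

Step 18 (key step). The most likely failure is intermolecular olefination (dimers, oligomers) outrunning ring closure, because the ten-membered transition state is strained and entropically costly. A second risk is slow base-induced loss of dimethylamine followed by the six-membered Michael closure of C10 on C13. The fallback closes the same C1=C10 bond by olefin metathesis; it sets out from 26 and returns at 29. Olefination of 26 with aqueous formaldehyde (K2CO3) would give the methylene tert-butyl ester F1. Aqueous trifluoroacetic acid would give the aldehyde acid F2. Wittig methylenation (Ph3P=CH2) would give the diene acid F3. Ring-closing metathesis (second-generation Hoveyda–Grubbs catalyst, camphorsulfonic acid to protonate the amine, toluene, high dilution) would give the macrocyclic acid F4, where the ring again favours the ring-cis alkene. Thioesterification (EtSH, EDC·HCl) leads to 29.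

Step 12. The most likely failure is poor facial selectivity at C7 relative to C6, because the polar model (C–O anti) and a purely steric model point to opposite faces. A second risk is 1,4-elimination of the silyloxy group from the allylmetal. The fallback lets a ring control the C7 face; it sets out from 13 and returns at 25. Desilylation of 13 (HF·pyridine) and acid lactonisation would give the hydroxy methylene lactone F5. Activation with NBS/Me2S and SN2′ attack of bromide would give the 3-(bromomethyl)butenolide F6. A Barbier reaction of F6 with 19 (Zn, THF/aq. NH4Cl) should add C8 to C7 anti to the C5 substituent, and through the E-type cyclic allylzinc should give the 7,8-anti product, the 8-epi alcohol F7. Mitsunobu esterification with 3-methylbutanoic acid (PPh3, diisopropyl azodicarboxylate) inverts C8 and gives 25.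

Step 19. The most likely failure is over-reduction: conjugate reduction or hydrosilylation of the enethioate or of the enal by the palladium hydride. A second risk is slowing of the catalyst by the tertiary amine. The fallback replaces the direct reduction by a redox detour through the acid; it sets out from 29 and returns at 30. Silver-assisted hydrolysis (AgNO3, 2,6-lutidine, THF/H2O) would give the macrocyclic acid F4. Isobutyl chloroformate and N-methylmorpholine would give the mixed anhydride F8, which NaBH4 reduces selectively to the allylic alcohol F9. MnO2 oxidises this one free allylic alcohol to 30, since O15 is still silylated.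

Step 2. The most likely failure is erosion of E selectivity, because an α-branched phosphonate meets an α-alkoxy aldehyde; partial epimerisation of 4 is a second risk. The fallback uses a stabilised phosphorane, whose olefinations of α-alkoxy aldehydes in aprotic solvents are reliably E-selective and need no base; it sets out from 2 and returns at 5. Alkylation of ethyl (triphenylphosphoranylidene)acetate with 2 (NaI, EtOAc, reflux) would give the phosphonium bromide F10. Aqueous NaOH would give the ylide F11, and a Wittig reaction of F11 with 4 in CH2Cl2 gives 5.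

## Further compounds

F1 | step 18 | tert-butyl (4R)-4-[(2R,3R,4R)-2-[(1E)-2-{[tert-butyl(diphenyl)silyl]oxymethyl}-4-(1,3-dioxolan-2-yl)but-1-enyl]-4-[(dimethylamino)methyl]-5-oxooxolan-3-yl]-2-methylidene-4-(3-methylbutanoyloxy)butanoate | CN(C)C[C@@H]1C(=O)O[C@H](/C=C(/CO[Si](c2ccccc2)(c2ccccc2)C(C)(C)C)CCC2OCCO2)[C@H]1[C@H](OC(=O)CC(C)C)CC(=C)C(=O)OC(C)(C)C
F2 | step 18 | (4R)-4-[(2R,3R,4R)-2-[(1E)-2-{[tert-butyl(diphenyl)silyl]oxymethyl}-5-oxopent-1-enyl]-4-[(dimethylamino)methyl]-5-oxooxolan-3-yl]-2-methylidene-4-(3-methylbutanoyloxy)butanoic acid | CN(C)C[C@@H]1C(=O)O[C@H](/C=C(/CO[Si](c2ccccc2)(c2ccccc2)C(C)(C)C)CCC=O)[C@H]1[C@H](OC(=O)CC(C)C)CC(=C)C(=O)O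
F3 | step 18 | (4R)-4-[(2R,3R,4R)-2-[(1E)-2-{[tert-butyl(diphenyl)silyl]oxymethyl}hexa-1,5-dienyl]-4-[(dimethylamino)methyl]-5-oxooxolan-3-yl]-2-methylidene-4-(3-methylbutanoyloxy)butanoic acid | CN(C)C[C@@H]1C(=O)O[C@H](/C=C(/CO[Si](c2ccccc2)(c2ccccc2)C(C)(C)C)CCC=C)[C@H]1[C@H](OC(=O)CC(C)C)CC(=C)C(=O)O
F4 | step 18 | (1(10)E,4E,6R,7R,8R,11R)-15-[tert-butyl(diphenyl)silyl]oxy-13-(dimethylamino)-8-(3-methylbutanoyloxy)-11,13-dihydrogermacra-1(10),4-dien-12,6-olid-14-oic acid | CN(C)C[C@@H]1C(=O)O[C@@H]2/C=C(/CO[Si](c3ccccc3)(c3ccccc3)C(C)(C)C)CC/C=C(/C(=O)O)C[C@@H](OC(=O)CC(C)C)[C@@H]12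
F5 | step 12 | (5R)-5-[(1E)-2-{[tert-butyl(diphenyl)silyl]oxymethyl}-4-(1,3-dioxolan-2-yl)but-1-enyl]-4-hydroxy-3-methylideneoxolan-2-one (both C4 epimers) | C=C1C(=O)O[C@H](/C=C(/CO[Si](c2ccccc2)(c2ccccc2)C(C)(C)C)CCC2OCCO2)C1O
F6 | step 12 | (5R)-3-(bromomethyl)-5-[(1E)-2-{[tert-butyl(diphenyl)silyl]oxymethyl}-4-(1,3-dioxolan-2-yl)but-1-enyl]furan-2(5H)-one | O=C1O[C@H](/C=C(/CO[Si](c2ccccc2)(c2ccccc2)C(C)(C)C)CCC2OCCO2)C=C1CBr
F7 | step 12 | tert-butyl (4S)-4-[(2R,3R)-2-[(1E)-2-{[tert-butyl(diphenyl)silyl]oxymethyl}-4-(1,3-dioxolan-2-yl)but-1-enyl]-4-methylidene-5-oxooxolan-3-yl]-2-(diethoxyphosphoryl)-4-hydroxybutanoate (8-epi alcohol) | C=C1C(=O)O[C@H](/C=C(/CO[Si](c2ccccc2)(c2ccccc2)C(C)(C)C)CCC2OCCO2)[C@H]1[C@@H](O)CC(C(=O)OC(C)(C)C)P(=O)(OCC)OCC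
F8 | step 19 | mixed anhydride of F4 with isobutyl carbonic acid (C14 carbonyl–O–CO2CH2CHMe2) | CN(C)C[C@@H]1C(=O)O[C@@H]2/C=C(/CO[Si](c3ccccc3)(c3ccccc3)C(C)(C)C)CC/C=C(/C(=O)OC(=O)OCC(C)C)C[C@@H](OC(=O)CC(C)C)[C@@H]12
F9 | step 19 | (1(10)E,4E,6R,7R,8R,11R)-15-[tert-butyl(diphenyl)silyl]oxy-13-(dimethylamino)-14-hydroxy-8-(3-methylbutanoyloxy)-11,13-dihydrogermacra-1(10),4-dien-12,6-olide | CN(C)C[C@@H]1C(=O)O[C@@H]2/C=C(/CO[Si](c3ccccc3)(c3ccccc3)C(C)(C)C)CC/C=C(/CO)C[C@@H](OC(=O)CC(C)C)[C@@H]12
F10 | step 2 | [1-ethoxy-4-(1,3-dioxolan-2-yl)-1-oxobutan-2-yl]triphenylphosphonium bromide | CCOC(=O)C(CCC1OCCO1)[P+](c1ccccc1)(c1ccccc1)c1ccccc1.[Br-]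
F11 | step 2 | ethyl 4-(1,3-dioxolan-2-yl)-2-(triphenyl-λ5-phosphanylidene)butanoate | CCOC(=O)C(CCC1OCCO1)=P(c1ccccc1)(c1ccccc1)c1ccccc1
A1 | alternative 1 | open-chain alkenyl iodide: methyl ester with C6 aldehyde, C5 iodide trans to C15, 8-O-triethylsilyl, 14-O-PMB, 15-O-TBS | I/C=C(/CO[Si](C)(C)C(C)(C)C)CC/C=C(/COCc1ccc(OC)cc1)C[C@@H](O[Si](CC)(CC)CC)[C@H](C=O)C(=C)C(=O)OC
A2 | alternative 1 | protected germacranolide (8-O-triethylsilyl, 14-O-PMB, 15-O-TBS, methylene lactone) | C=C1C(=O)O[C@@H]2/C=C(/CO[Si](C)(C)C(C)(C)C)CC/C=C(/COCc3ccc(OC)cc3)C[C@@H](O[Si](CC)(CC)CC)[C@@H]12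
A3 | alternative 2 | open-chain (Z)-2-(bromomethyl) tert-butyl enoate with C8 aldehyde (6-O-TBS, 15-O-TBS, 14-O-PMB) | BrC/C(C(=O)OC(C)(C)C)=C\[C@H](O[Si](C)(C)C(C)(C)C)/C=C(/CO[Si](C)(C)C(C)(C)C)CC/C=C(/COCc1ccc(OC)cc1)CC=O
A4 | alternative 2 | ten-membered hydroxy tert-butyl ester (8-OH, 6-O-TBS, 15-O-TBS, 14-O-PMB, C11=C13) | C=C(C(=O)OC(C)(C)C)[C@H]1[C@H](O[Si](C)(C)C(C)(C)C)/C=C(/CO[Si](C)(C)C(C)(C)C)CC/C=C(/COCc2ccc(OC)cc2)C[C@H]1O
A5 | alternative 3 | methylene lactone with C2 primary iodide and C1 alkenyl bromide (Br cis to C9), 8-O-(3-methylbutanoyl), 14-O-PMB, 15-O-TBS | C=C1C(=O)O[C@H](/C=C(/CO[Si](C)(C)C(C)(C)C)CCI)[C@H]1[C@H](OC(=O)CC(C)C)C/C(COCc1ccc(OC)cc1)=C\Br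
A6 | alternative 3 | 14-O-PMB, 15-O-TBS protected ten-membered lactone | C=C1C(=O)O[C@@H]2/C=C(/CO[Si](C)(C)C(C)(C)C)CC/C=C(/COCc3ccc(OC)cc3)C[C@@H](OC(=O)CC(C)C)[C@@H]12
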